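**Plan**

Numbering: ring A (C1–C6) carries the biaryl bond at C1, OH at C2 and C3 and a 3-methoxyphenethyl arm at C5; ring B (C1'–C6') carries the second arm at C2' and OH at C4' and C5'.
Enabling feature: the C2 hydroxyl lies next to the biaryl bond and so next to C2', which is para to the C5' oxygen; a carbenium carbon held on O2 reaches C2' through a six-membered ring (O2, C2, C1, C1', C2', bridge carbon).
Retrosynthesis: add an O2–C(bridge) bond and three O-benzyl groups (all cleaved by hydrogenolysis); cut C2'–C(bridge) and O2–C(bridge) of the resulting 6H-benzo[c]chromene to a biaryl phenol and an arylacetaldehyde acetal; cut C1–C1' (Suzuki–Miyaura); cut the ring A arm at its olefin (Wittig).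
Forward: ring A bromophenol with its bibenzyl arm, then ring B by cross-coupling, then closure of the pyran ring, which installs the ring B bridge carbon, then reductive opening of that ring together with debenzylation.
Stereochemistry: the target has no stereocentre; the single one made in the key step forms as a racemate and becomes a CH2 group in the last step.

Key step: step 9

Remark on the chemistry: the biaryl axis has only one non-hydrogen ortho substituent on each ring and is taken as freely rotating, so isoplagilin is treated as achiral.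

**Route**

Step 1
Reactants: 1 3-(benzyloxy)-4-hydroxybenzaldehyde
Product: 2 3-(benzyloxy)-5-bromo-4-hydroxybenzaldehyde
Conditions: Br2 (1.05 equiv), NaOAc, AcOH, rt
Reagents that add atoms: bromine, BrBr
Why: Electrophilic aromatic bromination goes to the only free position ortho to the hydroxyl (para is blocked by the formyl group), as in the bromination of vanillin, and the acetate buffer keeps HBr from the benzyl ether.

Step 2
Reactants: 2 3-(benzyloxy)-5-bromo-4-hydroxybenzaldehyde; 3 (3-methoxybenzyl)triphenylphosphonium chloride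
Product: 5 2-(benzyloxy)-6-bromo-4-[2-(3-methoxyphenyl)ethenyl]phenol (E/Z mixture), via phosphorus ylide 4 (not isolated)
Conditions: 3 (1.4 equiv), KOtBu (2.6 equiv), THF, 0 °C to 50 °C; aq. NH4Cl
Reagents that add atoms: none
Why: Wittig olefination with the semi-stabilised ylide 4 in excess, one extra equivalent of base resting on the phenol, should give the stilbene with loss of Ph3PO, and the E/Z mixture is of no concern because step 3 saturates the double bond.

Step 3
Reactants: 5 2-(benzyloxy)-6-bromo-4-[2-(3-methoxyphenyl)ethenyl]phenol (E/Z mixture)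
Product: 6 2-(benzyloxy)-6-bromo-4-[2-(3-methoxyphenyl)ethyl]phenol
Conditions: p-toluenesulfonyl hydrazide (excess), NaOAc, DME/H2O, reflux
Reagents that add atoms: none
Why: Diimide reduction, with HN=NH released thermally from the sulfonyl hydrazide, transfers H2 to the C=C bond in a concerted manner and leaves the aryl bromide and the benzyl ether alone, which hydrogenation over palladium would not.

Step 4
Reactants: 7 1,2-bis(benzyloxy)benzene
Product: 8 1,2-bis(benzyloxy)-4-bromobenzene
Conditions: NBS (1.05 equiv), MeCN, 0 °C to rt, dark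
Reagents that add atoms: N-bromosuccinimide, O=C1CCC(=O)N1Br
Why: Electrophilic aromatic bromination of a catechol diether with NBS in acetonitrile is expected to stop at the monobromide para to one alkoxy group, and ionic conditions spare the benzylic CH2 groups.

Step 5
Reactants: 8 1,2-bis(benzyloxy)-4-bromobenzene
Product: 9 2-[3,4-bis(benzyloxy)phenyl]-4,4,5,5-tetramethyl-1,3,2-dioxaborolane
Conditions: B2pin2, PdCl2(dppf) (dppf = 1,1'-bis(diphenylphosphino)ferrocene, cat.), KOAc, 1,4-dioxane, 90 °C
Reagents that add atoms: bis(pinacolato)diboron, CC1(C)OB(OC1(C)C)B1OC(C)(C)C(C)(C)O1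
Why: Miyaura borylation of an unhindered, electron-rich aryl bromide is routine, and the weak acetate base avoids homocoupling.

Step 6
Reactants: 6 2-(benzyloxy)-6-bromo-4-[2-(3-methoxyphenyl)ethyl]phenol; 9 2-[3,4-bis(benzyloxy)phenyl]-4,4,5,5-tetramethyl-1,3,2-dioxaborolane
Product: 10 2-(benzyloxy)-6-[3,4-bis(benzyloxy)phenyl]-4-[2-(3-methoxyphenyl)ethyl]phenol
Conditions: Pd(OAc)2 (cat.), 2-dicyclohexylphosphino-2',6'-dimethoxybiphenyl (SPhos), K3PO4, toluene/H2O, 90 °C
Reagents that add atoms: none
Why: Suzuki–Miyaura coupling of an unprotected ortho-bromophenol with a boronate lacking ortho substituents should proceed with an electron-rich biarylphosphine ligand, and the benzyl ethers are inert to it.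

Step 7
Reactants: 11 2-(3-methoxyphenyl)ethanol
Product: 12 (3-methoxyphenyl)acetaldehyde
Conditions: PhI(OAc)2 (1.1 equiv), 2,2,6,6-tetramethylpiperidine-1-oxyl (TEMPO, cat.), CH2Cl2, rt; crude aldehyde used at once
Reagents that add atoms: none
Why: Oxoammonium-mediated (TEMPO) oxidation of a primary alcohol stops at the aldehyde under nearly neutral conditions, which suits an enolisable arylacetaldehyde.

Step 8
Reactants: 12 (3-methoxyphenyl)acetaldehyde
Product: 13 1-(2,2-dimethoxyethyl)-3-methoxybenzene
Conditions: HC(OMe)3, MeOH, p-TsOH·H2O (cat.), rt; Et3N quench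
Reagents that add atoms: trimethyl orthoformate, COC(OC)OC; methanol, CO
Why: Acid-catalysed acetalisation driven by the orthoformate as water scavenger converts the labile aldehyde into a storable dimethyl acetal.

Step 9
Reactants: 10 2-(benzyloxy)-6-[3,4-bis(benzyloxy)phenyl]-4-[2-(3-methoxyphenyl)ethyl]phenol; 13 1-(2,2-dimethoxyethyl)-3-methoxybenzene
Product: 16 4,8,9-tris(benzyloxy)-6-(3-methoxybenzyl)-2-[2-(3-methoxyphenyl)ethyl]-6H-benzo[c]chromene (racemic), via mixed aryl methyl acetal 14 (not isolated), via aryloxycarbenium ion 15 (not isolated)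
Conditions: 13 (1.5 equiv, slow addition), Me3SiOTf (20 mol %), 4 Å MS, CH2Cl2, −20 °C to rt; Et3N quench
Reagents that add atoms: none
Why: Acid exchanges one methoxy group of 13 for the phenol oxygen of 10 to give mixed acetal 14, which loses methanol (taken up by the sieves) to form aryloxycarbenium ion 15; ring B attacks this ion in an intramolecular Friedel–Crafts reaction and rearomatises. The closest known reaction type is the oxa-Pictet–Spengler cyclisation of aryl-tethered hydroxyls with acetals, used here in its phenolic form on a biaryl-2-ol. The pyran ring closes in a 6-endo-trig mode with respect to the C=O+ bond, through the phenol oxygen, two ring A carbons, two ring B carbons and the carbenium carbon. The new stereocentre at C6 of the chromene is under no control and forms as a racemate, which is acceptable because step 10 turns this carbon into a CH2 group. The step needs site selectivity between the two ring B carbons ortho to the biaryl bond: the reacting one is para to a benzyloxy group and flanked by hydrogen, whereas the other is only ortho-activated and wedged between the biaryl bond and a benzyloxy group, the same para preference that governs Pictet–Spengler closures onto 3,4-dialkoxyphenyl rings. Should a methoxycarbenium ion attack ring B first, the resulting benzylic methyl ether is expected to ionise and be captured by the phenol, giving the same product.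

Step 10
Reactants: 16 4,8,9-tris(benzyloxy)-6-(3-methoxybenzyl)-2-[2-(3-methoxyphenyl)ethyl]-6H-benzo[c]chromene (racemic)
Product: 17 isoplagilin, 2',5-bis[2-(3-methoxyphenyl)ethyl]biphenyl-2,3,4',5'-tetrol
Conditions: H2 (4 atm), Pd(OH)2/C, EtOAc/AcOH, 40 °C; work-up under argon
Reagents that add atoms: none
Why: Catalytic hydrogenolysis cleaves the three benzyl aryl ethers and the cyclic benzylic aryl ether C6–O bond, which is activated by the para oxygen on ring B (after debenzylation a para-hydroxybenzyl aryl ether that ionises readily in acetic acid and is reduced on palladium), while the methyl ethers are untouched.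

**Compound list**

1 | 3-(benzyloxy)-4-hydroxybenzaldehyde | O=Cc1ccc(O)c(OCc2ccccc2)c1 | starting material
2 | 3-(benzyloxy)-5-bromo-4-hydroxybenzaldehyde | O=Cc1cc(Br)c(O)c(OCc2ccccc2)c1 | intermediate
3 | (3-methoxybenzyl)triphenylphosphonium chloride | COc1cccc(C[P+](c2ccccc2)(c2ccccc2)c2ccccc2)c1.[Cl-] | starting material
4 | (3-methoxybenzylidene)triphenylphosphorane, formed in the flask | COc1cccc(C=P(c2ccccc2)(c2ccccc2)c2ccccc2)c1 | intermediate
5 | 2-(benzyloxy)-6-bromo-4-[2-(3-methoxyphenyl)ethenyl]phenol, E/Z mixture (geometry left open) | COc1cccc(C=Cc2cc(Br)c(O)c(OCc3ccccc3)c2)c1 | intermediate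
6 | 2-(benzyloxy)-6-bromo-4-[2-(3-methoxyphenyl)ethyl]phenol | COc1cccc(CCc2cc(Br)c(O)c(OCc3ccccc3)c2)c1 | intermediate
7 | 1,2-bis(benzyloxy)benzene | c1ccc(COc2ccccc2OCc2ccccc2)cc1 | starting material
8 | 1,2-bis(benzyloxy)-4-bromobenzene | Brc1ccc(OCc2ccccc2)c(OCc2ccccc2)c1 | intermediate
9 | 2-[3,4-bis(benzyloxy)phenyl]-4,4,5,5-tetramethyl-1,3,2-dioxaborolane | CC1(C)OB(c2ccc(OCc3ccccc3)c(OCc3ccccc3)c2)OC1(C)C | intermediate
10 | 2-(benzyloxy)-6-[3,4-bis(benzyloxy)phenyl]-4-[2-(3-methoxyphenyl)ethyl]phenol | COc1cccc(CCc2cc(OCc3ccccc3)c(O)c(-c3ccc(OCc4ccccc4)c(OCc4ccccc4)c3)c2)c1 | intermediate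
11 | 2-(3-methoxyphenyl)ethanol | COc1cccc(CCO)c1 | starting material
12 | (3-methoxyphenyl)acetaldehyde | COc1cccc(CC=O)c1 | intermediate
13 | 1-(2,2-dimethoxyethyl)-3-methoxybenzene | COc1cccc(CC(OC)OC)c1 | intermediate
14 | 1-(benzyloxy)-3-[3,4-bis(benzyloxy)phenyl]-2-[1-methoxy-2-(3-methoxyphenyl)ethoxy]-5-[2-(3-methoxyphenyl)ethyl]benzene, racemic mixed acetal formed in the flask | COc1cccc(CCc2cc(OCc3ccccc3)c(OC(OC)Cc3cccc(OC)c3)c(-c3ccc(OCc4ccccc4)c(OCc4ccccc4)c3)c2)c1 | intermediate
15 | {2-(benzyloxy)-6-[3,4-bis(benzyloxy)phenyl]-4-[2-(3-methoxyphenyl)ethyl]phenyl}[2-(3-methoxyphenyl)ethylidene]oxonium, formed in the flask | COc1cccc(CCc2cc(OCc3ccccc3)c([O+]=CCc3cccc(OC)c3)c(-c3ccc(OCc4ccccc4)c(OCc4ccccc4)c3)c2)c1 | intermediate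
16 | 4,8,9-tris(benzyloxy)-6-(3-methoxybenzyl)-2-[2-(3-methoxyphenyl)ethyl]-6H-benzo[c]chromene, racemic at C6 | COc1cccc(CC2Oc3c(OCc4ccccc4)cc(CCc4cccc(OC)c4)cc3-c3cc(OCc4ccccc4)c(OCc4ccccc4)cc32)c1 | intermediate
17 | isoplagilin, 2',5-bis[2-(3-methoxyphenyl)ethyl]biphenyl-2,3,4',5'-tetrol (achiral) | COc1cccc(CCc2cc(O)c(O)c(-c3cc(O)c(O)cc3CCc3cccc(OC)c3)c2)c1 | target

**Count and risks**

Total steps: 10. Longest linear sequence: 6 steps (steps 1, 2, 3, 6, 9, 10).

Steps most likely to fail:

1. Step 9. The acetal may ionise to the methoxycarbenium ion and condense with itself, through its enol ether or its own methoxy-activated ring, faster than the hindered phenol captures it. Prolonged acid may also shift benzyl groups or reopen the new benzylic C–O bond with elimination to a stilbene; that olefin would still be reduced in step 10. Fallback: the ring B bridge carbon is installed before the biaryl bond, setting out from bromophenol 6. Commercial 3,4-bis(benzyloxy)benzaldehyde is brominated (Br2, NaOAc, AcOH) para to its 3-benzyloxy group to give 2-bromo-4,5-bis(benzyloxy)benzaldehyde F1. Wittig olefination of F1 with ylide 4 (from 3 and KOtBu, as in step 2) gives 1,2-bis(benzyloxy)-4-bromo-5-[2-(3-methoxyphenyl)ethenyl]benzene F2. Miyaura borylation (B2pin2, PdCl2(dppf), KOAc, dioxane) converts it into the pinacol boronate F3. Suzuki–Miyaura coupling of F3 with 6 (Pd(OAc)2, SPhos, K3PO4) gives 2-(benzyloxy)-6-{4,5-bis(benzyloxy)-2-[2-(3-methoxyphenyl)ethenyl]phenyl}-4-[2-(3-methoxyphenyl)ethyl]phenol F4. Hydrogenation over Pd/C saturates the olefin and removes the benzyl groups, returning to the route at 17.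

2. Step 10. The benzyl ethers may cleave while the cyclic benzylic C–O bond resists, because in the twisted pyran ring it is poorly aligned with the ring B π system on the catalyst surface. Fallback: from 16 the pyran ring is opened first by ionic hydrogenation (Et3SiH, CF3CO2H, CH2Cl2, 0 °C). Ionisation at the benzylic carbon, stabilised by the para benzyloxy group and with the phenol as leaving group, followed by hydride transfer should give 2-(benzyloxy)-6-{4,5-bis(benzyloxy)-2-[2-(3-methoxyphenyl)ethyl]phenyl}-4-[2-(3-methoxyphenyl)ethyl]phenol F5. Neutral hydrogenolysis (H2, Pd/C, EtOAc/MeOH, rt) then removes the three benzyl groups and returns to the route at 17.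

3. Step 2. The aldehyde reacts as its phenoxide, whose para oxido group lowers the electrophilicity of the carbonyl, so the olefination may stall. Fallback: from 2, addition of 3-methoxybenzylmagnesium chloride (3 equiv, THF, 0 °C; the first equivalent deprotonates the phenol) should give 2-(benzyloxy)-6-bromo-4-[1-hydroxy-2-(3-methoxyphenyl)ethyl]phenol F6. Ionic deoxygenation of this para-hydroxybenzylic alcohol (Et3SiH, CF3CO2H, CH2Cl2, 0 °C) leads directly to bibenzyl 6, where the route is rejoined without passing through 5.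

**Further compounds**

F1 | step 9 | 2-bromo-4,5-bis(benzyloxy)benzaldehyde | O=Cc1cc(OCc2ccccc2)c(OCc2ccccc2)cc1Br
F2 | step 9 | 1,2-bis(benzyloxy)-4-bromo-5-[2-(3-methoxyphenyl)ethenyl]benzene, E/Z mixture | COc1cccc(C=Cc2cc(OCc3ccccc3)c(OCc3ccccc3)cc2Br)c1
F3 | step 9 | 2-{4,5-bis(benzyloxy)-2-[2-(3-methoxyphenyl)ethenyl]phenyl}-4,4,5,5-tetramethyl-1,3,2-dioxaborolane, E/Z mixture | COc1cccc(C=Cc2cc(OCc3ccccc3)c(OCc3ccccc3)cc2B2OC(C)(C)C(C)(C)O2)c1
F4 | step 9 | 2-(benzyloxy)-6-{4,5-bis(benzyloxy)-2-[2-(3-methoxyphenyl)ethenyl]phenyl}-4-[2-(3-methoxyphenyl)ethyl]phenol, E/Z mixture | COc1cccc(C=Cc2cc(OCc3ccccc3)c(OCc3ccccc3)cc2-c2cc(CCc3cccc(OC)c3)cc(OCc3ccccc3)c2O)c1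
F5 | step 10 | 2-(benzyloxy)-6-{4,5-bis(benzyloxy)-2-[2-(3-methoxyphenyl)ethyl]phenyl}-4-[2-(3-methoxyphenyl)ethyl]phenol | COc1cccc(CCc2cc(OCc3ccccc3)c(O)c(-c3cc(OCc4ccccc4)c(OCc4ccccc4)cc3CCc3cccc(OC)c3)c2)c1
F6 | step 2 | 2-(benzyloxy)-6-bromo-4-[1-hydroxy-2-(3-methoxyphenyl)ethyl]phenol, racemic | COc1cccc(CC(O)c2cc(Br)c(O)c(OCc3ccccc3)c2)c1
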